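**Retrosynthetic overview**
1. Target ⇒ 4-bromo-3-butyl-5-methylidenefuran-2(5H)-one. The two exocyclic bromines are installed last, by two rounds of Br2 addition and HBr loss.
2. ⇒ 4-bromo-3-butyl-3-hydroxy-5-methylfuran-2(3H)-one. The C3=C4/C5=CH2 diene comes from a net 1,4-loss of water.
3. ⇒ 2-hydroxy-2-(prop-1-yn-1-yl)hexanoic acid. Key disconnection: the ring O1–C5 bond, made together with C4–Br by a 5-endo-dig bromolactonisation.
4. ⇒ ethyl 2-oxohexanoate + propynyl Grignard reagent (C–C bond at the carbinol carbon).
5. Ring order: the butenolide is the only ring and is closed in the second step.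

Assumption: the target has no stereocentre and its exocyclic alkene carbon carries two identical bromines, so it is achiral. "Single enantiomer" therefore means the one constitution drawn, and racemic intermediates are acceptable.

**Step 1**
Reactants: 1 ethyl 2-oxohexanoate; 2 prop-1-yn-1-ylmagnesium bromide (CH3C≡CMgBr, 0.5 M in THF)
Product: 4 2-hydroxy-2-(prop-1-yn-1-yl)hexanoic acid (racemic), via hydroxy ester 3 (not isolated)
Conditions: CH3C≡CMgBr (1.1 equiv), THF, −78 °C to 0 °C; then LiOH (3 equiv), H2O/MeOH, rt; then 1 M HCl
Reagents that add atoms: prop-1-yn-1-ylmagnesium bromide (CC#C[Mg]Br); lithium hydroxide ([Li+].[OH-])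
Why: Grignard 1,2-addition of a weakly basic alkynyl nucleophile goes to the ketone carbonyl, which is more electrophilic than the ester, and ester saponification in the same flask follows; the new stereocentre forms racemic and is erased in step 2.

**Step 2**
Reactants: 4 2-hydroxy-2-(prop-1-yn-1-yl)hexanoic acid
Product: 7 4-bromo-3-butyl-5-methylidenefuran-2(5H)-one, via bromo enol lactone 5 (not isolated), via allylic bromide 6 (not isolated)
Conditions: NBS (1.05 equiv), Ph3P=S (5 mol%), dry CH2Cl2, 0 °C to rt, dark; then Me3SiBr (2 equiv), 0 °C to rt; then Et3N (4 equiv), 0 °C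
Reagents that add atoms: N-bromosuccinimide (O=C1CCC(=O)N1Br)
Why: Proposed new method: this is a dehydrative 5-endo-dig bromolactonisation of a free tertiary α-hydroxy-β,γ-alkynoic acid, in which Lewis-base-activated bromenium bridges the alkyne, the electron-poor carbinol carbon pushes the positive charge onto the methyl-bearing alkyne carbon, and the carboxyl oxygen closes there anti to bromine, so the ring C–O bond and the C4–Br bond form together with no alkene-geometry problem because C2 is still sp3; Me3SiBr then exchanges the tertiary allylic OH for bromide with allylic transposition (SN1' through the allyl cation stabilised by the ring oxygen, giving the conjugated butenolide 6), and Et3N removes HBr (E2) from the only β-hydrogens left, those of the methyl group; the closest known reaction types are the iodocyclisation of 2,2-dialkyl-3-alkynoic acids to 4-iodofuran-2(3H)-ones and the halogen-intercepted Meyer–Schuster rearrangement, neither shown on α-hydroxy acids or with this dehydrative exit, and no stereocentre survives.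

**Step 3**
Reactants: 7 4-bromo-3-butyl-5-methylidenefuran-2(5H)-one
Product: 11 4-bromo-3-butyl-5-(dibromomethylidene)furan-2(5H)-one, via tribromide 8 (not isolated), via Z-bromomethylidene lactone 9 (not isolated), via tetrabromide 10 (not isolated)
Conditions: Br2 (1.05 equiv), CH2Cl2, 0 °C, dark; Et3N (1.1 equiv), 0 °C; Br2 (1.3 equiv), rt, dark; Et3N (1.6 equiv), 0 °C
Reagents that add atoms: bromine (BrBr)
Why: Two rounds of bromination–dehydrobromination (electrophilic Br2 addition to the exocyclic enol-ester alkene, then E2 loss of the labile tertiary C5 bromide) act only at the exocyclic carbon, because the tetrasubstituted electron-poor C3=C4 bond and, in the dark, the butyl chain are inert; the Z geometry of 9 is erased in the achiral product.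

**Compound list**
1 | ethyl 2-oxohexanoate | CCCCC(=O)C(=O)OCC | starting material
2 | prop-1-yn-1-ylmagnesium bromide | CC#C[Mg]Br | starting material
3 | ethyl 2-hydroxy-2-(prop-1-yn-1-yl)hexanoate (racemic) | CCCCC(O)(C#CC)C(=O)OCC | intermediate
4 | 2-hydroxy-2-(prop-1-yn-1-yl)hexanoic acid (racemic) | CCCCC(O)(C#CC)C(=O)O | intermediate
5 | 4-bromo-3-butyl-3-hydroxy-5-methylfuran-2(3H)-one (racemic) | CCCCC1(O)C(Br)=C(C)OC1=O | intermediate
6 | 4,5-dibromo-3-butyl-5-methylfuran-2(5H)-one (racemic) | CCCCC1=C(Br)C(C)(Br)OC1=O | intermediate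
7 | 4-bromo-3-butyl-5-methylidenefuran-2(5H)-one | CCCCC1=C(Br)C(=C)OC1=O | intermediate
8 | 4,5-dibromo-5-(bromomethyl)-3-butylfuran-2(5H)-one (racemic) | CCCCC1=C(Br)C(Br)(CBr)OC1=O | intermediate
9 | (5Z)-4-bromo-5-(bromomethylidene)-3-butylfuran-2(5H)-one | CCCCC1=C(Br)/C(=C/Br)OC1=O | intermediate
10 | 4,5-dibromo-3-butyl-5-(dibromomethyl)furan-2(5H)-one (racemic) | CCCCC1=C(Br)C(Br)(C(Br)Br)OC1=O | intermediate
11 | 4-bromo-3-butyl-5-(dibromomethylidene)furan-2(5H)-one | CCCCC1=C(Br)C(=C(Br)Br)OC1=O | target

**Totals**
Total step count: 3. Longest linear sequence: 3. Step 3 can be run in one flask because only an ammonium bromide salt accumulates between the four additions.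

**Steps most likely to fail**

Step 2 (the proposed new step).
- Risks: NBS may oxidatively decarboxylate the α-hydroxy acid to oct-2-yn-4-one. The deactivated alkyne may react slowly. The C3 leaving group may depart by 1,2-elimination toward the butyl chain.
- Fallback, all known reaction types: it sets out from 1 and comes back at 7.
- Wittig olefination of 1 with 1-(triphenylphosphoranylidene)propan-2-one (toluene, reflux) gives ethyl 2-butyl-4-oxopent-2-enoate F1.
- Br2 (CHCl3) adds across the alkene to give ethyl 2,3-dibromo-2-butyl-4-oxopentanoate F2.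
- Et3N removes the hydrogen α to the ketone and expels the C2 bromide (E1cB) to give ethyl 3-bromo-2-butyl-4-oxopent-2-enoate F3.
- Hot aqueous HBr/AcOH cleaves the ester, equilibrates the alkene geometry and closes the lactol 4-bromo-3-butyl-5-hydroxy-5-methylfuran-2(5H)-one F4.
- P2O5 (CH2Cl2, reflux) dehydrates F4 to 7.

Step 3.
- Risks: the second Br2 addition to the electron-poor bromodiene 9 may be slow. Bromide or amine may debrominate the crowded tetrabromide 10 back to 9. Residual amine consumes bromine.
- Fallback: it sets out from 7 and comes back at 11. It replaces the base-driven addition–elimination by acid-side ketone chemistry.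
- NBS in aqueous THF gives the lactol 4-bromo-5-(bromomethyl)-3-butyl-5-hydroxyfuran-2(5H)-one F5.
- Acid-catalysed α-bromination of its open bromomethyl ketone tautomer (Br2, HBr/AcOH, 50 °C) gives 4-bromo-3-butyl-5-(dibromomethyl)-5-hydroxyfuran-2(5H)-one F6.
- Dehydrative enol lactonisation in concentrated H2SO4 (100 °C) gives 11.

Step 1.
- Risks: the Grignard reagent may enolise keto ester 1, or some may attack the ester.
- Fallback: it sets out from 2 and comes back at 3. It reverses the order of the two C–C bond formations.
- Reagent 2 is added to excess diethyl oxalate at −78 °C to give ethyl 2-oxopent-3-ynoate F7, a keto ester with no α-hydrogens.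
- n-BuMgCl with LaCl3·2LiCl (THF, −78 °C) adds 1,2 to its ketone to give 3, which is saponified as in step 1.

**Further compounds**
F1 | step 2 | ethyl 2-butyl-4-oxopent-2-enoate (E/Z mixture) | CCCCC(=CC(C)=O)C(=O)OCC
F2 | step 2 | ethyl 2,3-dibromo-2-butyl-4-oxopentanoate (racemic diastereomer mixture) | CCCCC(Br)(C(Br)C(C)=O)C(=O)OCC
F3 | step 2 | ethyl 3-bromo-2-butyl-4-oxopent-2-enoate (E/Z mixture) | CCCCC(=C(Br)C(C)=O)C(=O)OCC
F4 | step 2 | 4-bromo-3-butyl-5-hydroxy-5-methylfuran-2(5H)-one (racemic) | CCCCC1=C(Br)C(C)(O)OC1=O
F5 | step 3 | 4-bromo-5-(bromomethyl)-3-butyl-5-hydroxyfuran-2(5H)-one (racemic) | CCCCC1=C(Br)C(O)(CBr)OC1=O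
F6 | step 3 | 4-bromo-3-butyl-5-(dibromomethyl)-5-hydroxyfuran-2(5H)-one (racemic) | CCCCC1=C(Br)C(O)(C(Br)Br)OC1=O
F7 | step 1 | ethyl 2-oxopent-3-ynoate | CC#CC(=O)C(=O)OCC
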